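The runs are calculated with constants of no real substance.

Start with an easy step, a count that needs no integration.

- east: Q 0.10 M; D 0.080 M; J 10 µM; the very flask that is asked about, followed so far
- flask: Q 0.10 M; D 0.0800 M; J 10 µM; time 8.0 d

east run (percent of the Q charged)

| time / h | Z / % | Q / % |
|---|---|---|
| 10.0 | 44.9 | 53.5 |
| 30.0 | 76.5 | 23.8 |
| 60.0 | 81.5 | 21.0 |
| 96.0 | 80.4 | 19.0 |
| 120 | 78.9 | 21.8 |
| 144 | 79.6 | 19.9 |

(readings scatter by 1 percentage point)

1. Z, in percent of the Q first charged, at 8.0 d
2. which option adds most Z ("none" when 2 percentage points or less is all one gets) (red / violet / teal / green / none)
3. Z present, with what was taken out counted in, in percent of the Q first charged, after red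
4. Z present, with what was taken out counted in, in percent of the Q first charged, after violet

- red: at 8.0 d add D, 100% of the amount charged, then wait 15 d
- violet: change nothing and wait 15 d more
- teal: at 8.0 d add J, 100% of the amount charged, then wait 15 d
- green: at 8.0 d take out 90% of the Z then present, then wait 15 d

- what is taken out of Z is counted as made
- additions bring no volume worth counting

Follow one molecule of D through the flask, and take as a working assumption that it leaves as one Z, costs one Q and gives J back. Then a bench rule follows, and you can reckon it from the charges:

ceiling = D charged / Q charged = 0.0800 M / 0.10 M = 80.0%

Call this the ceiling: the most Z, in percent of the Q charged, that the D charge can pay for. On that count, while it stands under 100 %, D is the limiting reagent.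

Now test it against something other than the charges. The east readings from 60.0 h to 144 h average

mean Z = 80.1%

This is level with the ceiling, each reading scattering by 1 percentage point. Z plus Q reads 99.5% at the last east reading. So expect 80.0% in the flask at 8.0 d, and the same after violet. Teal and green leave the D count as it was, so expect no gain from them.

The rule stops working where the ratio passes 100 %. Reckon it for red:

(D charged + D added) / Q charged = 160%

Here the D charged and added exceeds the Q charged, so the ratio no longer bounds Z. Take the Q charge, 100 %, as the bound in red. That is a bound and not a promise: the Q above the ceiling asks each J charged for 2000 further turnovers.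

The forecast gives 80% now, red as best, 98% after red and 80% after violet, on the ground that “Red supplies D, so the remaining Q should convert”. Its figure after red stands under my bound.

The flask gives 80.0% Z at 8.0 d, 80.0% after violet and 100% after red, a gain of 20 points, while teal and green gain 0 points.

G → L + X (k = 1100 /min); D + L ⇌ E (K = 7.60 /M, k = 4100 /M/min); E → J + Z (k = 27.0 /min); Q + J ⇌ G (K = 11.0 /M, k = 50000 /M/min) At 192 h the flask has 0% of its D and 20.0% of its Q still free, with Z at the ceiling of 80.0%. Now put the ceiling to the neighbour with 0.40 M of Q: 0.0800 M / 0.40 M = 20.0%. That neighbour flask reaches 20.0% Z and ends with 80.0% of its Q.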